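**Retrosynthetic overview**
1. Target 29 ⇒ allylic alcohol 28 (oxidation) ⇒ silyl ether 27 ⇒ hydroxy acid 17 + trienoic acid 25 (ester bond at C4).
2. 17 ⇒ bicyclic keto acid 8 by vinylogous hydroxylation at C4 and C1 alkylation with allylic bromide 12.
3. 8 ⇒ 6 (the carvone isopropenyl group steers the stereochemistry and is then cut off); ring B (cyclopentenone) ⇒ aldol condensation of a 1,4-diketone ⇒ the two propargyl groups of 3.
4. 3 ⇒ (R)-carvone 1 (ring A) + CO2 + propargyl bromide: cathodic β-carboxylation and propargylation of the electrogenerated enolate make the C7–CO2 bond and the C7a quaternary centre.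
5. 25 ⇒ (2R)-2-methylbutan-1-ol 18 by Wittig and vinylogous Horner–Wadsworth–Emmons chain extension; ring A comes from carvone, ring B is closed second.

Ring positions follow 1H-indene numbering (C1–C3, C3a, C4–C7, C7a). None of these steps has been run; conditions are proposals.

Assumption: (2R)-2-methylbutan-1-ol 18 is bought as the enantiopure alcohol, because the sec-butyl centre in the given SMILES is R and the common S alcohol would give the wrong epimer.

**Step 1**
Reactants: 1 (R)-carvone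
Product: 3 prop-2-yn-1-yl (1R,2S,5R)-2-methyl-3-oxo-5-(prop-1-en-2-yl)-2-(prop-2-yn-1-yl)cyclohexane-1-carboxylate, via magnesium enolate carboxylate 2 (not isolated)
Conditions: undivided cell, Mg anode, glassy-carbon cathode, CO2 (1 atm), Bu4NBr (0.1 M), DMF, −10 °C, 8 mA cm−2, 2.2 F mol−1; then Ar sparge (25 °C), HC≡CCH2Br (5 equiv), 25 → 40 °C
Reagents that add atoms: carbon dioxide, O=C=O; 3-bromoprop-1-yne (propargyl bromide), C#CCBr
Why: Proposed new method: cathodic reduction of the enone gives a radical anion whose β-carbon adds to CO2 anti to the C5 isopropenyl group, a second electron gives the Mg-bound enolate (held reversibly as its CO2 adduct until degassing), and this enolate is then C-propargylated anti to the new carboxylate (methyl ends cis to CO2R) while the carboxylate is O-propargylated; the closest known reactions are the Mg-anode electroreductive β-carboxylation of enones, which stops at the protonated keto acid, and the cuprate conjugate addition–enolate alkylation of carvone, whose trans,trans course it copies.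

**Step 2**
Reactants: 3 bis-propargyl keto ester
Product: 6 (5R,7R,7aS)-7a-methyl-2-oxo-5-(prop-1-en-2-yl)-2,4,5,6,7,7a-hexahydro-1H-indene-7-carboxylic acid, via acetonyl ester triketone 4 (not isolated), via diketo carboxylate 5 (not isolated)
Conditions: Ph3PAuNTf2 (3 mol%), H2O (10 equiv), 1,4-dioxane, 60 °C; then KOH (5 equiv), MeOH/H2O, 0 °C (1 h) → 60 °C; aq. HCl
Reagents that add atoms: water, O; potassium hydroxide, [K+].[OH-]
Why: Carbonyl-assisted gold-catalysed Markovnikov hydration turns both propargyl groups into acetonyl groups, cold hydroxide first cleaves the activated 2-oxopropyl ester so that C7 becomes a non-epimerisable carboxylate, and the 1,4-diketone then closes ring B by intramolecular aldol condensation; no stereocentre is touched.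

**Step 3**
Reactants: 6 isopropenyl hydrindenone acid
Product: 8 (7R,7aS)-7a-methyl-2-oxo-2,4,5,6,7,7a-hexahydro-1H-indene-7-carboxylic acid, via methoxy hydroperoxide 7 (not isolated)
Conditions: O3, MeOH/CH2Cl2, −78 °C (Sudan Red 7B end point); then FeSO4·7H2O (1.2 equiv), PhSH (3 equiv), −78 → 23 °C
Reagents that add atoms: none
Why: Dealkenylative hydrogenation: the isopropenyl group, far more nucleophilic than the enone C=C, is ozonised in MeOH to the α-methoxy hydroperoxide, divalent iron reduces it to an alkoxy radical that β-fragments (methyl acetate) to the C5 radical, and PhSH caps it by hydrogen-atom transfer; the C5 stereocentre is erased on purpose and C7/C7a are untouched.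

**Step 4**
Reactants: 9 2-methylidenepropane-1,3-diol
Product: 11 2-({[tert-butyl(dimethyl)silyl]oxy}methyl)prop-2-en-1-ol, via monosodium alkoxide 10 (not isolated)
Conditions: NaH (1.0 equiv), THF, 0 → 23 °C; then TBSCl (1.0 equiv)
Reagents that add atoms: tert-butyl(chloro)dimethylsilane (TBSCl), CC(C)(C)[Si](C)(C)Cl
Why: Monosilylation of a symmetric diol through its sparingly soluble monosodium alkoxide (O-silylation); no stereocentre.

**Step 5**
Reactants: 11 mono-TBS diol
Product: 12 {[2-(bromomethyl)prop-2-en-1-yl]oxy}(tert-butyl)dimethylsilane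
Conditions: Ph3PBr2 (1.2 equiv), imidazole (1.3 equiv), CH2Cl2, 0 °C
Reagents that add atoms: dibromo(triphenyl)-λ5-phosphane (Ph3PBr2), BrP(Br)(c1ccccc1)(c1ccccc1)c1ccccc1
Why: Appel-type deoxybromination through the alkoxyphosphonium salt (SN2 by bromide), with imidazole protecting the silyl ether from HBr.

**Step 6**
Reactants: 8 bicyclic keto acid; 12 allylic bromide
Product: 14 (1R,7R,7aS)-1-[2-({[tert-butyl(dimethyl)silyl]oxy}methyl)prop-2-en-1-yl]-7a-methyl-2-oxo-2,4,5,6,7,7a-hexahydro-1H-indene-7-carboxylic acid, via dilithium dienolate carboxylate 13 (not isolated)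
Conditions: LiN(i-Pr)2 (2.3 equiv), THF, −78 °C; then 12 (1.4 equiv), DMPU, −78 → −40 °C; aq. HCl (pH 3)
Reagents that add atoms: none
Why: Kinetic α′-deprotonation of the cyclopentenone (the acid is masked as its lithium carboxylate) and SN2 C-alkylation of the cross-conjugated dienolate; the electrophile should enter C1 on the face of the angular methyl, away from the C7 ring carbon carrying the solvated carboxylate, giving 1R, which should also be the thermodynamic epimer at this epimerisable centre.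

**Step 7**
Reactants: 14 C1-alkylated keto acid
Product: 17 (1R,4S,7R,7aS)-1-[2-({[tert-butyl(dimethyl)silyl]oxy}methyl)prop-2-en-1-yl]-4-hydroxy-7a-methyl-2-oxo-2,4,5,6,7,7a-hexahydro-1H-indene-7-carboxylic acid, via bis-silyl dienol ether 15 (not isolated), via hydroxy silyl ester 16 (not isolated)
Conditions: TBSOTf (3.2 equiv), Et3N (5 equiv), CH2Cl2, −78 → 0 °C; pentane filtration; then mCPBA (1.1 equiv), CH2Cl2, −40 °C; then aq. citric acid, THF, 23 °C
Reagents that add atoms: 3-chloroperoxybenzoic acid (mCPBA), OOC(=O)c1cccc(Cl)c1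
Why: Vinylogous Rubottom oxidation: soft enolisation removes a γ-hydrogen at C4 (the α′-hydrogen at C1 is tertiary and shielded) to give the linear silyl dienol ether, and the peracid attacks its terminus C4 axially through a chair-like transition state on the β face, as electrophiles do at C6 of steroidal 3,5-dienol ethers, setting 4S (OH cis to the angular methyl); the less nucleophilic side-chain alkene is left alone.

**Step 8**
Reactants: 18 (2R)-2-methylbutan-1-ol; 19 2-(triphenyl-λ5-phosphanylidene)propanal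
Product: 21 (2E,4R)-2,4-dimethylhex-2-enal, via (2R)-2-methylbutanal 20 (not isolated)
Conditions: PhI(OAc)2 (1.1 equiv), TEMPO (10 mol%), CH2Cl2, 23 °C; then 19 (1.3 equiv), 45 °C (sealed)
Reagents that add atoms: none
Why: TEMPO/PhI(OAc)2 oxidation gives the volatile α-branched aldehyde, which is olefinated in the same flask by the stabilised formyl ylide (E-selective Wittig reaction); the weakly basic ylide leaves the α-stereocentre intact.

**Step 9**
Reactants: 21 enal; 22 ethyl (2E)-4-(diethoxyphosphoryl)but-2-enoate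
Product: 25 (2E,4E,6E,8R)-6,8-dimethyldeca-2,4,6-trienoic acid, via lithiated phosphonate 23 (not isolated), via ethyl trienoate 24 (not isolated)
Conditions: 22 (1.3 equiv), LiN(SiMe3)2 (1.25 equiv), THF, −78 °C; then 21, −78 → 0 °C; then LiOH (5 equiv), MeOH/H2O, 23 °C; aq. HCl
Reagents that add atoms: lithium hydroxide, [Li+].[OH-]
Why: Vinylogous Horner–Wadsworth–Emmons olefination through the α-carbon of the phosphonate anion builds the 4E double bond and keeps 2E, and hydroxide then saponifies the ethyl ester in the same flask; the stereocentre is remote.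

**Step 10**
Reactants: 17 hydroxy acid; 25 trienoic acid
Product: 27 (1R,4S,7R,7aS)-1-[2-({[tert-butyl(dimethyl)silyl]oxy}methyl)prop-2-en-1-yl]-4-{[(2E,4E,6E,8R)-6,8-dimethyldeca-2,4,6-trienoyl]oxy}-7a-methyl-2-oxo-2,4,5,6,7,7a-hexahydro-1H-indene-7-carboxylic acid, via mixed anhydride 26 (not isolated)
Conditions: 25 (2.5 equiv), 2,4,6-Cl3C6H2COCl (2.5 equiv), Et3N (6 equiv), PhMe, 23 °C; then 17, DMAP (3 equiv), 23 °C; then aq. NaHCO3/THF; aq. HCl (pH 3)
Reagents that add atoms: none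
Why: Yamaguchi esterification: the trienoic mixed anhydride acylates the axial allylic 4-OH under DMAP catalysis with retention at C4; any mixed anhydride formed at the hindered C7 carboxyl is hydrolysed in the bicarbonate quench, and lactonisation onto C4 would need a boat ring A.

**Step 11**
Reactants: 27 silyl ether
Product: 28 (1R,4S,7R,7aS)-4-{[(2E,4E,6E,8R)-6,8-dimethyldeca-2,4,6-trienoyl]oxy}-1-[2-(hydroxymethyl)prop-2-en-1-yl]-7a-methyl-2-oxo-2,4,5,6,7,7a-hexahydro-1H-indene-7-carboxylic acid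
Conditions: HF·pyridine, pyridine/THF, 0 → 23 °C
Reagents that add atoms: none
Why: Fluoride-driven cleavage of the primary TBS ether (Si–F bond formation) in a buffered medium that spares the trienoate, the enone and C1.

**Step 12**
Reactants: 28 allylic alcohol
Product: 29 (1R,4S,7R,7aS)-4-{[(2E,4E,6E,8R)-6,8-dimethyldeca-2,4,6-trienoyl]oxy}-1-(2-formylprop-2-en-1-yl)-7a-methyl-2-oxo-2,4,5,6,7,7a-hexahydro-1H-indene-7-carboxylic acid (CNP0277819.3)
Conditions: Dess–Martin periodinane (1.3 equiv), CH2Cl2, 0 → 23 °C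
Reagents that add atoms: none
Why: Dess–Martin oxidation of the primary allylic alcohol to the 2-substituted acrolein under non-basic conditions that tolerate the free acid and should not epimerise C1 or isomerise the triene.

**Compound list**
1 | (R)-carvone, (5R)-2-methyl-5-(prop-1-en-2-yl)cyclohex-2-en-1-one | CC1=CC[C@H](CC1=O)C(C)=C | starting material
2 | magnesium (1R,5R)-2-methyl-3-oxido-5-(prop-1-en-2-yl)cyclohex-2-ene-1-carboxylate | [Mg+2].[O-]C(=O)[C@H]1C(C)=C([O-])C[C@H](C(C)=C)C1 | intermediate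
3 | prop-2-yn-1-yl (1R,2S,5R)-2-methyl-3-oxo-5-(prop-1-en-2-yl)-2-(prop-2-yn-1-yl)cyclohexane-1-carboxylate | C#CCOC(=O)[C@H]1[C@](C)(CC#C)C(=O)C[C@H](C(C)=C)C1 | intermediate
4 | 2-oxopropyl (1R,2S,5R)-2-methyl-3-oxo-2-(2-oxopropyl)-5-(prop-1-en-2-yl)cyclohexane-1-carboxylate | CC(=O)COC(=O)[C@H]1[C@](C)(CC(C)=O)C(=O)C[C@H](C(C)=C)C1 | intermediate
5 | potassium (1R,2S,5R)-2-methyl-3-oxo-2-(2-oxopropyl)-5-(prop-1-en-2-yl)cyclohexane-1-carboxylate | [K+].[O-]C(=O)[C@H]1[C@](C)(CC(C)=O)C(=O)C[C@H](C(C)=C)C1 | intermediate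
6 | (5R,7R,7aS)-7a-methyl-2-oxo-5-(prop-1-en-2-yl)-2,4,5,6,7,7a-hexahydro-1H-indene-7-carboxylic acid | C1C(=O)C=C2C[C@H](C(C)=C)C[C@@H](C(=O)O)[C@@]21C | intermediate
7 | (5R,7R,7aS)-5-(1-hydroperoxy-1-methoxyethyl)-7a-methyl-2-oxo-2,4,5,6,7,7a-hexahydro-1H-indene-7-carboxylic acid (side-chain carbon epimers) | C1C(=O)C=C2C[C@H](C(C)(OC)OO)C[C@@H](C(=O)O)[C@@]21C | intermediate
8 | (7R,7aS)-7a-methyl-2-oxo-2,4,5,6,7,7a-hexahydro-1H-indene-7-carboxylic acid | C1C(=O)C=C2CCC[C@@H](C(=O)O)[C@@]21C | intermediate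
9 | 2-methylidenepropane-1,3-diol | C=C(CO)CO | starting material
10 | sodium 2-(hydroxymethyl)prop-2-en-1-olate | [Na+].[O-]CC(=C)CO | intermediate
11 | 2-({[tert-butyl(dimethyl)silyl]oxy}methyl)prop-2-en-1-ol | C=C(CO)CO[Si](C)(C)C(C)(C)C | intermediate
12 | {[2-(bromomethyl)prop-2-en-1-yl]oxy}(tert-butyl)dimethylsilane | C=C(CBr)CO[Si](C)(C)C(C)(C)C | intermediate
13 | dilithium (7R,7aS)-7a-methyl-2-oxido-5,6,7,7a-tetrahydro-4H-indene-7-carboxylate | [Li+].[Li+].C1=C([O-])C=C2CCC[C@@H](C(=O)[O-])[C@@]21C | intermediate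
14 | (1R,7R,7aS)-1-[2-({[tert-butyl(dimethyl)silyl]oxy}methyl)prop-2-en-1-yl]-7a-methyl-2-oxo-2,4,5,6,7,7a-hexahydro-1H-indene-7-carboxylic acid | CC(C)(C)[Si](C)(C)OCC(=C)C[C@H]1C(=O)C=C2CCC[C@@H](C(=O)O)[C@@]21C | intermediate
15 | tert-butyl(dimethyl)silyl (1R,7R,7aS)-2-{[tert-butyl(dimethyl)silyl]oxy}-1-[2-({[tert-butyl(dimethyl)silyl]oxy}methyl)prop-2-en-1-yl]-7a-methyl-5,6,7,7a-tetrahydro-1H-indene-7-carboxylate | CC(C)(C)[Si](C)(C)OCC(=C)C[C@H]1C(O[Si](C)(C)C(C)(C)C)=CC2=CCC[C@@H](C(=O)O[Si](C)(C)C(C)(C)C)[C@@]21C | intermediate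
16 | tert-butyl(dimethyl)silyl (1R,4S,7R,7aS)-1-[2-({[tert-butyl(dimethyl)silyl]oxy}methyl)prop-2-en-1-yl]-4-hydroxy-7a-methyl-2-oxo-2,4,5,6,7,7a-hexahydro-1H-indene-7-carboxylate | CC(C)(C)[Si](C)(C)OCC(=C)C[C@H]1C(=O)C=C2[C@@H](O)CC[C@@H](C(=O)O[Si](C)(C)C(C)(C)C)[C@@]21C | intermediate
17 | (1R,4S,7R,7aS)-1-[2-({[tert-butyl(dimethyl)silyl]oxy}methyl)prop-2-en-1-yl]-4-hydroxy-7a-methyl-2-oxo-2,4,5,6,7,7a-hexahydro-1H-indene-7-carboxylic acid | CC(C)(C)[Si](C)(C)OCC(=C)C[C@H]1C(=O)C=C2[C@@H](O)CC[C@@H](C(=O)O)[C@@]21C | intermediate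
18 | (2R)-2-methylbutan-1-ol | CC[C@@H](C)CO | starting material
19 | 2-(triphenyl-λ5-phosphanylidene)propanal | CC(C=O)=P(c1ccccc1)(c1ccccc1)c1ccccc1 | starting material
20 | (2R)-2-methylbutanal | CC[C@@H](C)C=O | intermediate
21 | (2E,4R)-2,4-dimethylhex-2-enal | CC[C@@H](C)/C=C(\C)C=O | intermediate
22 | ethyl (2E)-4-(diethoxyphosphoryl)but-2-enoate | CCOC(=O)/C=C/CP(=O)(OCC)OCC | starting material
23 | lithium (2E)-1-(diethoxyphosphoryl)-4-ethoxy-4-oxobut-2-en-1-ide | [Li+].CCOC(=O)/C=C/[CH-]P(=O)(OCC)OCC | intermediate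
24 | ethyl (2E,4E,6E,8R)-6,8-dimethyldeca-2,4,6-trienoate | CCOC(=O)/C=C/C=C/C(C)=C/[C@H](C)CC | intermediate
25 | (2E,4E,6E,8R)-6,8-dimethyldeca-2,4,6-trienoic acid | OC(=O)/C=C/C=C/C(C)=C/[C@H](C)CC | intermediate
26 | (2E,4E,6E,8R)-6,8-dimethyldeca-2,4,6-trienoic 2,4,6-trichlorobenzoic anhydride | O=C(OC(=O)c1c(Cl)cc(Cl)cc1Cl)/C=C/C=C/C(C)=C/[C@H](C)CC | intermediate
27 | (1R,4S,7R,7aS)-1-[2-({[tert-butyl(dimethyl)silyl]oxy}methyl)prop-2-en-1-yl]-4-{[(2E,4E,6E,8R)-6,8-dimethyldeca-2,4,6-trienoyl]oxy}-7a-methyl-2-oxo-2,4,5,6,7,7a-hexahydro-1H-indene-7-carboxylic acid | CC(C)(C)[Si](C)(C)OCC(=C)C[C@H]1C(=O)C=C2[C@@H](OC(=O)/C=C/C=C/C(C)=C/[C@H](C)CC)CC[C@@H](C(=O)O)[C@@]21C | intermediate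
28 | (1R,4S,7R,7aS)-4-{[(2E,4E,6E,8R)-6,8-dimethyldeca-2,4,6-trienoyl]oxy}-1-[2-(hydroxymethyl)prop-2-en-1-yl]-7a-methyl-2-oxo-2,4,5,6,7,7a-hexahydro-1H-indene-7-carboxylic acid | OCC(=C)C[C@H]1C(=O)C=C2[C@@H](OC(=O)/C=C/C=C/C(C)=C/[C@H](C)CC)CC[C@@H](C(=O)O)[C@@]21C | intermediate
29 | (1R,4S,7R,7aS)-4-{[(2E,4E,6E,8R)-6,8-dimethyldeca-2,4,6-trienoyl]oxy}-1-(2-formylprop-2-en-1-yl)-7a-methyl-2-oxo-2,4,5,6,7,7a-hexahydro-1H-indene-7-carboxylic acid | C=C(C=O)C[C@H]1C(=O)C=C2[C@@H](OC(=O)/C=C/C=C/C(C)=C/[C@H](C)CC)CC[C@@H](C(=O)O)[C@@]21C | target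

**Step count**
Total: 12 steps. Longest linear sequence: 8 steps (steps 1, 2, 3, 6, 7, 10, 11, 12).

**Three steps most likely to fail**

Step 1 (the proposed new reaction). The radical anion may hydrodimerise, or the magnesium enolate may be protonated or O-alkylated instead of C-propargylated. The fallback uses known chemistry and sets out from 1. Conjugate addition of (i-PrO)Me2SiCH2MgCl with CuI (10 mol%) in THF at −78 °C, followed by trapping of the enolate with propargyl bromide and HMPA, gives silyl ketone F1 with the same trans,trans relationship. Tamao oxidation (H2O2, KF, KHCO3, THF/MeOH) gives hydroxymethyl ketone F2. Jones oxidation (CrO3, H2SO4, acetone, 0 °C) gives keto acid F3. Under the conditions of step 2, F3 is hydrated and cyclised and comes back to the route at 6.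

Step 7. Enolisation may go toward C1 (a cyclopentadienyl silyl ether, then C1 hydroxylation), or the peracid may attack the α face. The fallback sets out from 8 and fixes the C4–O bond through a tether. Wohl–Ziegler bromination (NBS, AIBN, PhCF3, 80 °C) gives γ-bromo enone F4 as a C4 epimer mixture. NaHCO3 and LiBr in DMF at 50 °C interconvert the bromide epimers by exchange, and the C7 carboxylate, which reaches only the β face, displaces the α bromide to give bridged lactone F5. F5 has only bridgehead hydrogens at C4 and C7, so LiN(i-Pr)2 and 12 alkylate C1 to give alkylated lactone F6; the C1 epimer ratio is corrected with DBU if needed. LiOH in THF/H2O opens the lactone and the route is rejoined at 17.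

Step 10. The axial 4-OH is hindered, and activation of the free C7 acid could lead to lactone or oligomers. The fallback sets out from 17 and changes the protecting-group plan. Alkylative esterification (allyl bromide, KHCO3, DMF) gives allyl ester F7. The same Yamaguchi acylation with 25 gives acylated allyl ester F8. Pd(PPh3)4 with morpholine in THF removes the allyl group and the route is rejoined at 27.

**Further compounds**
F1 | step 1 | (2S,3R,5R)-3-{[dimethyl(propan-2-yloxy)silyl]methyl}-2-methyl-5-(prop-1-en-2-yl)-2-(prop-2-yn-1-yl)cyclohexan-1-one | CC(C)O[Si](C)(C)C[C@H]1[C@](C)(CC#C)C(=O)C[C@H](C(C)=C)C1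
F2 | step 1 | (2S,3R,5R)-3-(hydroxymethyl)-2-methyl-5-(prop-1-en-2-yl)-2-(prop-2-yn-1-yl)cyclohexan-1-one | OC[C@H]1[C@](C)(CC#C)C(=O)C[C@H](C(C)=C)C1
F3 | step 1 | (1R,2S,5R)-2-methyl-3-oxo-5-(prop-1-en-2-yl)-2-(prop-2-yn-1-yl)cyclohexane-1-carboxylic acid | OC(=O)[C@H]1[C@](C)(CC#C)C(=O)C[C@H](C(C)=C)C1
F4 | step 7 | (7R,7aS)-4-bromo-7a-methyl-2-oxo-2,4,5,6,7,7a-hexahydro-1H-indene-7-carboxylic acid (C4 epimers) | C1C(=O)C=C2C(Br)CC[C@@H](C(=O)O)[C@@]21C
F5 | step 7 | (4S,7R,7aS)-4-hydroxy-7a-methyl-2-oxo-2,4,5,6,7,7a-hexahydro-1H-indene-7-carboxylic acid 7,4-lactone | C1C(=O)C=C2[C@@H]3CC[C@@H](C(=O)O3)[C@@]21C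
F6 | step 7 | (1R,4S,7R,7aS)-1-[2-({[tert-butyl(dimethyl)silyl]oxy}methyl)prop-2-en-1-yl]-4-hydroxy-7a-methyl-2-oxo-2,4,5,6,7,7a-hexahydro-1H-indene-7-carboxylic acid 7,4-lactone | CC(C)(C)[Si](C)(C)OCC(=C)C[C@H]1C(=O)C=C2[C@@H]3CC[C@@H](C(=O)O3)[C@@]21C
F7 | step 10 | prop-2-en-1-yl (1R,4S,7R,7aS)-1-[2-({[tert-butyl(dimethyl)silyl]oxy}methyl)prop-2-en-1-yl]-4-hydroxy-7a-methyl-2-oxo-2,4,5,6,7,7a-hexahydro-1H-indene-7-carboxylate | CC(C)(C)[Si](C)(C)OCC(=C)C[C@H]1C(=O)C=C2[C@@H](O)CC[C@@H](C(=O)OCC=C)[C@@]21C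
F8 | step 10 | prop-2-en-1-yl (1R,4S,7R,7aS)-1-[2-({[tert-butyl(dimethyl)silyl]oxy}methyl)prop-2-en-1-yl]-4-{[(2E,4E,6E,8R)-6,8-dimethyldeca-2,4,6-trienoyl]oxy}-7a-methyl-2-oxo-2,4,5,6,7,7a-hexahydro-1H-indene-7-carboxylate | CC(C)(C)[Si](C)(C)OCC(=C)C[C@H]1C(=O)C=C2[C@@H](OC(=O)/C=C/C=C/C(C)=C/[C@H](C)CC)CC[C@@H](C(=O)OCC=C)[C@@]21C
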